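**Retrosynthetic overview** (flavanone numbering: O1, C2, C3, C4, C4a, C5–C8, C8a; ring A = benzo ring, ring C = pyranone, ring B = 2-aryl group)

- Ring C is cut across C2–C3 and O1–C8a in one formal [4+2]: 3,4-dimethoxybenzaldehyde supplies C2=O1 (and ring B), and a C3=C4(OSiMe3)–C4a=C8a silyloxydiene supplies the rest.
- Enabling feature: in ring A the free C8–OH is para to the C5–OMe, and C8a is the only unsubstituted ring carbon, lying between C8 and the acyl-bearing C4a. Ring A can therefore be carried as a p-quinone monoketal (C8 carbonyl, C5 dimethyl ketal) in which C8a is an electrophilic sp2 CH.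
- After O1–C8a bond formation, loss of MeOH from C5 re-aromatises ring A and leaves exactly the 8-OH/5-OMe pattern; C2 (S) is set by catalyst control in the C2–C3 aldol event.
- Ring order: ring A is bought aromatic (2',3',4'-trimethoxyacetophenone), oxygenated at C8 (bromination, Br→OH) and dearomatised (PhI(OAc)2/MeOH); ring C is closed and ring A re-aromatised in the last step.

Key step: step 5

Remark: compounds 1 and 7 are taken as commercial. The oxazaborolidinone catalyst of step 5 is prepared just before use from N-tosyl-D-tryptophan and butylboronic acid and is not counted as a step.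

**Step 1**
Reactants: 1 1-(2,3,4-trimethoxyphenyl)ethan-1-one
Product: 2 1-(5-bromo-2,3,4-trimethoxyphenyl)ethan-1-one
Conditions: NBS, MeCN, 0 °C → rt
Reagents that add atoms: N-bromosuccinimide, O=C1CCC(=O)N1Br
Why: Electrophilic aromatic bromination should go to C5, which is para to the 2-OMe, ortho to the 4-OMe and meta to the acetyl group, whereas C6 is ortho to the acyl group and para only to the twisted central OMe; NBS in a polar aprotic solvent without acid should leave the methyl ketone alone.

**Step 2**
Reactants: 2 1-(5-bromo-2,3,4-trimethoxyphenyl)ethan-1-one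
Product: 4 1-(5-hydroxy-2,3,4-trimethoxyphenyl)ethan-1-one, via aryl pinacol boronate 3 (not isolated)
Conditions: B2pin2, PdCl2(dppf) (3 mol%), KOAc, 1,4-dioxane, 90 °C; then Oxone (2KHSO5·KHSO4·K2SO4), acetone/H2O, 0 °C
Reagents that add atoms: bis(pinacolato)diboron, CC1(C)OB(OC1(C)C)B1OC(C)(C)C(C)(C)O1 (boron of intermediate 3); potassium peroxymonosulfate, [K+].OOS(=O)(=O)[O-] (oxygen of 4)
Why: Miyaura borylation under weak-base conditions should tolerate the methyl ketone, and oxidation of the boronate (1,2-aryl shift from boron to oxygen) should give the phenol under base-free conditions.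

**Step 3**
Reactants: 4 1-(5-hydroxy-2,3,4-trimethoxyphenyl)ethan-1-one
Product: 5 3-acetyl-4,4,5,6-tetramethoxycyclohexa-2,5-dien-1-one
Conditions: PhI(OAc)2, MeOH, 0 °C
Reagents that add atoms: methanol, CO
Why: Oxidative dearomatisation of a p-methoxyphenol by a λ3-iodane in methanol should deliver solvent to the para carbon that already carries OMe (the 2-OMe carbon next to the acetyl group), giving the p-quinone monoketal.

**Step 4**
Reactants: 5 3-acetyl-4,4,5,6-tetramethoxycyclohexa-2,5-dien-1-one
Product: 6 4,4,5,6-tetramethoxy-3-[1-(trimethylsilyloxy)ethenyl]cyclohexa-2,5-dien-1-one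
Conditions: Me3SiCl, then LiN(SiMe3)2 (in situ quench), THF, −78 °C; non-aqueous work-up, used at once
Reagents that add atoms: chlorotrimethylsilane, C[Si](C)(C)Cl
Why: Internal-quench enol silane formation: the acetyl CH3 is the only enolisable position (the ring carbonyl has no α-hydrogen), and the hindered amide with silyl chloride already present should trap the dienolate on oxygen before it can add to the ene-dione of unreacted 5.

**Step 5**
Reactants: 6 4,4,5,6-tetramethoxy-3-[1-(trimethylsilyloxy)ethenyl]cyclohexa-2,5-dien-1-one; 7 3,4-dimethoxybenzaldehyde (1.3 equiv)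
Product: 10 (2S)-2-(3,4-dimethoxyphenyl)-8-hydroxy-5,6,7-trimethoxy-2,3-dihydro-4H-chromen-4-one, via silyl aldol ether 8 (not isolated), via 8a-H dienone 9 (not isolated)
Conditions: (4R)-2-butyl-4-(1H-indol-3-ylmethyl)-3-(4-methylphenylsulfonyl)-1,3,2-oxazaborolidin-5-one (20 mol%), EtCN, −78 °C; then Me3SiOSO2CF3 (10 mol%), −78 → −30 °C; pH 7 buffer
Reagents that add atoms: none
Why: Proposed new method: the boron Lewis acid binds aldehyde 7 and the CH2 terminus of enol silane 6 adds to it (Mukaiyama aldol with silyl transfer) to give silyl ether 8; catalytic silyl triflate then ionises the ketal, the silyloxy oxygen attacks C8a (SN2′ with respect to the ketal, equivalent to conjugate addition to the C4 acyl-enone), Me3SiOMe is released and dienone 9 tautomerises to the phenol. The closest known reaction types are the oxazaborolidinone-catalysed Mukaiyama aldol of 1-aryl-1-silyloxyethenes with aldehydes, including its aldol-then-acid extension to dihydropyranones (stepwise hetero-Diels–Alder), and the acid-promoted SN2′ substitution of quinone monoketals at the carbon α to the carbonyl that gives ortho-substituted p-methoxyphenols; new is their combination with an intramolecular oxygen nucleophile. Ring C, the only ring formed, closes by 6-endo-trig attack of O1 on C8a, so that overall the aldehyde C=O adds across the C3=C4–C4a=C8a diene in a formal [4+2], while ring A is only re-aromatised. C2 is the only stereocentre and is set in the C–C bond-forming event by the catalyst: Si-face attack on the aldehyde is predicted for the D-tryptophan-derived enantiomer by the indole-stacking model of the boron-bound aldehyde and should be confirmed on the first run (the antipode is equally accessible); the cyclisation does not touch C2. The step needs the aldol to precede any ketal ionisation, which the weakly oxophilic boron catalyst at −78 °C and addition of the silyl triflate only after 6 is consumed should secure, and it needs C8a rather than ipso C5 attack, which is secured because attack at the ketal carbon is reversible ketal exchange whereas attack at C8a is followed by irreversible aromatisation, and because the β-carbons of the ring enone are blocked (C4a fully substituted, C6 methoxylated). Aromatisation and the Si–O bond of Me3SiOMe should also pull the otherwise unfavourable aldol equilibrium of this electron-rich aldehyde forward.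

**Compound list**

1 | 1-(2,3,4-trimethoxyphenyl)ethan-1-one | CC(=O)c1ccc(OC)c(OC)c1OC | starting material
2 | 1-(5-bromo-2,3,4-trimethoxyphenyl)ethan-1-one | CC(=O)c1cc(Br)c(OC)c(OC)c1OC | intermediate
3 | 1-[2,3,4-trimethoxy-5-(4,4,5,5-tetramethyl-1,3,2-dioxaborolan-2-yl)phenyl]ethan-1-one | CC(=O)c1cc(B2OC(C)(C)C(C)(C)O2)c(OC)c(OC)c1OC | intermediate (not isolated)
4 | 1-(5-hydroxy-2,3,4-trimethoxyphenyl)ethan-1-one | CC(=O)c1cc(O)c(OC)c(OC)c1OC | intermediate
5 | 3-acetyl-4,4,5,6-tetramethoxycyclohexa-2,5-dien-1-one | CC(=O)C1=CC(=O)C(OC)=C(OC)C1(OC)OC | intermediate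
6 | 4,4,5,6-tetramethoxy-3-[1-(trimethylsilyloxy)ethenyl]cyclohexa-2,5-dien-1-one | C=C(O[Si](C)(C)C)C1=CC(=O)C(OC)=C(OC)C1(OC)OC | intermediate
7 | 3,4-dimethoxybenzaldehyde | COc1ccc(C=O)cc1OC | starting material
8 | 3-[(3S)-3-(3,4-dimethoxyphenyl)-3-(trimethylsilyloxy)propanoyl]-4,4,5,6-tetramethoxycyclohexa-2,5-dien-1-one | COc1ccc([C@H](CC(=O)C2=CC(=O)C(OC)=C(OC)C2(OC)OC)O[Si](C)(C)C)cc1OC | intermediate (not isolated)
9 | (2S)-2-(3,4-dimethoxyphenyl)-5,6,7-trimethoxy-2,3-dihydro-4H-chromene-4,8(8aH)-dione (C8a configuration not defined) | COc1ccc([C@@H]2CC(=O)C3=C(OC)C(OC)=C(OC)C(=O)C3O2)cc1OC | intermediate (not isolated)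
10 | (2S)-2-(3,4-dimethoxyphenyl)-8-hydroxy-5,6,7-trimethoxy-2,3-dihydro-4H-chromen-4-one | COc1ccc([C@@H]2CC(=O)c3c(c(O)c(OC)c(OC)c3OC)O2)cc1OC | target

**Step count and risks**

Total steps: 5. Longest linear sequence: 5 steps (1 → 10); aldehyde 7 enters in step 5.

**Step 5 (proposed new method).** Possible failures:
- slow addition of the cross-conjugated enol silane to the electron-rich aldehyde, with competing intermolecular Mukaiyama–Michael addition or premature ketal ionisation;
- poor facial selectivity;
- leakage through ipso attack at the ketal carbon into the isomeric 6-hydroxy-5,7,8-trimethoxy series;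
- acid-induced ionisation of the benzylic C–O bond, eroding the configuration at C2.

The fallback uses known chemistry only; it sets out from phenol 4 and comes back at target 10. Palladium-catalysed ketone-directed ortho C–H hydroxylation at the only free ring position (Pd(OAc)2, K2S2O8, CF3CO2H/(CF3CO)2O, 50 °C; the phenol is masked in the flask as its trifluoroacetate) should give 3-acetyl-4,5,6-trimethoxy-1,2-phenylene bis(2,2,2-trifluoroacetate) F1 (not isolated), hydrolysed on aqueous work-up to 1-(2,3-dihydroxy-4,5,6-trimethoxyphenyl)ethan-1-one F2. Selective benzylation of the non-chelated hydroxyl (BnBr, K2CO3, acetone) should give 1-[3-(benzyloxy)-2-hydroxy-4,5,6-trimethoxyphenyl]ethan-1-one F3. Condensation with Me2NCH(OMe)2 (toluene, 90 °C) gives (2E)-1-[3-(benzyloxy)-2-hydroxy-4,5,6-trimethoxyphenyl]-3-(dimethylamino)prop-2-en-1-one F4, closed with HCl in CH2Cl2 to 8-(benzyloxy)-5,6,7-trimethoxy-4H-chromen-4-one F5. Asymmetric conjugate addition of (3,4-dimethoxyphenyl)boronic acid (Pd(OCOCF3)2, 4-tert-butyl-2-(pyridin-2-yl)-4,5-dihydrooxazole in the enantiomer that gives the 2S series, expected to be R, NH4PF6, H2O, ClCH2CH2Cl, 60 °C) should give (2S)-8-(benzyloxy)-2-(3,4-dimethoxyphenyl)-5,6,7-trimethoxy-2,3-dihydro-4H-chromen-4-one F6. Hydrogenolysis (H2, Pd/C, EtOAc) returns 10.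

**Step 4.** Possible failures: self-condensation by conjugate addition of the dienolate to the ene-dione of unreacted 5, attack of the amide on the dienone, and loss of the ketal during isolation of the enol silane.

The fallback avoids any preformed enol derivative; it sets out from monoketal 5 (with aldehyde 7) and comes back at target 10. A direct catalytic asymmetric aldol with a dinuclear zinc catalyst (Et2Zn, 10 mol%, and 2,6-bis{[2-(hydroxydiphenylmethyl)pyrrolidin-1-yl]methyl}-4-methylphenol, 5 mol%, in the enantiomer that directs Si-face attack, 4 Å molecular sieves, THF, −20 °C) should give 3-[(3S)-3-(3,4-dimethoxyphenyl)-3-hydroxypropanoyl]-4,4,5,6-tetramethoxycyclohexa-2,5-dien-1-one F7 as its zinc alkoxide. This should cyclise in the same flask by oxa-Michael addition at C8a, loss of methoxide from C5 and tautomerisation (completed with a trace of CF3CO2H if needed) to 10. Irreversible aromatisation is expected to draw the reversible aldol of the aromatic aldehyde forward.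

**Step 3.** Possible failures: conjugate (SN2′) addition of solvent methanol at the ring CH of the acyl-activated monoketal with re-aromatisation (over-methoxylation), and hydrolysis to the quinone during isolation.

The fallback makes the C2–C3 bond first in the aromatic series and dearomatises last, so that the monoketal is trapped by the tethered carbinol as it forms; it sets out from phenol 4 and comes back at target 10. Double silylation (Me3SiOSO2CF3, Et3N, CH2Cl2, 0 °C) should give trimethyl({2,3,4-trimethoxy-5-[1-(trimethylsilyloxy)ethenyl]phenoxy})silane F8. Mukaiyama aldol with 7 under the oxazaborolidinone catalyst of step 5 (EtCN, −78 °C), an ordinary aryl methyl ketone enol silane within the known scope, should give (3S)-3-(3,4-dimethoxyphenyl)-1-[2,3,4-trimethoxy-5-(trimethylsilyloxy)phenyl]-3-(trimethylsilyloxy)propan-1-one F9 (not isolated). Dilute HCl in THF on work-up frees (3S)-3-(3,4-dimethoxyphenyl)-3-hydroxy-1-(5-hydroxy-2,3,4-trimethoxyphenyl)propan-1-one F10. Oxidation with PhI(OAc)2 in MeOH at 0 °C should give monoketal F7 in the flask; solvent exchange to CH2Cl2 and a catalytic amount of CF3CO2H should then close ring C and re-aromatise ring A to 10.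

**Further compounds**

F1 | step 5 | 3-acetyl-4,5,6-trimethoxy-1,2-phenylene bis(2,2,2-trifluoroacetate) | CC(=O)c1c(OC(=O)C(F)(F)F)c(OC(=O)C(F)(F)F)c(OC)c(OC)c1OC
F2 | step 5 | 1-(2,3-dihydroxy-4,5,6-trimethoxyphenyl)ethan-1-one | CC(=O)c1c(O)c(O)c(OC)c(OC)c1OC
F3 | step 5 | 1-[3-(benzyloxy)-2-hydroxy-4,5,6-trimethoxyphenyl]ethan-1-one | CC(=O)c1c(O)c(OCc2ccccc2)c(OC)c(OC)c1OC
F4 | step 5 | (2E)-1-[3-(benzyloxy)-2-hydroxy-4,5,6-trimethoxyphenyl]-3-(dimethylamino)prop-2-en-1-one | CN(C)/C=C/C(=O)c1c(O)c(OCc2ccccc2)c(OC)c(OC)c1OC
F5 | step 5 | 8-(benzyloxy)-5,6,7-trimethoxy-4H-chromen-4-one | O=c1ccoc2c(OCc3ccccc3)c(OC)c(OC)c(OC)c12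
F6 | step 5 | (2S)-8-(benzyloxy)-2-(3,4-dimethoxyphenyl)-5,6,7-trimethoxy-2,3-dihydro-4H-chromen-4-one | COc1ccc([C@@H]2CC(=O)c3c(c(OCc4ccccc4)c(OC)c(OC)c3OC)O2)cc1OC
F7 | step 4 | 3-[(3S)-3-(3,4-dimethoxyphenyl)-3-hydroxypropanoyl]-4,4,5,6-tetramethoxycyclohexa-2,5-dien-1-one | COc1ccc([C@@H](O)CC(=O)C2=CC(=O)C(OC)=C(OC)C2(OC)OC)cc1OC
F8 | step 3 | trimethyl({2,3,4-trimethoxy-5-[1-(trimethylsilyloxy)ethenyl]phenoxy})silane | C=C(O[Si](C)(C)C)c1cc(O[Si](C)(C)C)c(OC)c(OC)c1OC
F9 | step 3 | (3S)-3-(3,4-dimethoxyphenyl)-1-[2,3,4-trimethoxy-5-(trimethylsilyloxy)phenyl]-3-(trimethylsilyloxy)propan-1-one | COc1ccc([C@H](CC(=O)c2cc(O[Si](C)(C)C)c(OC)c(OC)c2OC)O[Si](C)(C)C)cc1OC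
F10 | step 3 | (3S)-3-(3,4-dimethoxyphenyl)-3-hydroxy-1-(5-hydroxy-2,3,4-trimethoxyphenyl)propan-1-one | COc1ccc([C@@H](O)CC(=O)c2cc(O)c(OC)c(OC)c2OC)cc1OC
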